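**Strategy.** The plan builds the bromotrimethylcyclopentane ring (C1' quaternary, C2' gem-dimethyl, C3' CHBr, C4', C5') by a [3+2] annulation that forms C1'–C5' and C2'–C3' in one operation. It exploits the vicinal fully substituted pair C1'/C2' next to the functionalised C3'. The enolate of an α-methyl β-keto ester (C1', C2') opens an activated cyclopropylphosphonium salt (C3'–C5'), and the ylide so formed olefinates the acetyl group. The ester carbon later becomes C3 of enone ring A: a Shapiro vinyllithium acylates a ring B lactone and a 6-endo Heck reaction closes ring A. Double Appel inversion, epoxidation and epoxide hydrolysis finish the synthesis.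

Key step: step 2

Remark on the chemistry: primed locants denote the cyclopentane; the bicycle is numbered as naphthalen-2(1H)-one (ring A = C1–C4, C4a, C8a; ring B = C4a–C8a). Step 2 gives a racemate, and the enantiomers are parted in step 5.

Step 1
Reactants: 1 cyclopropyl(triphenyl)phosphonium bromide
Product: 4 [1-(phenylsulfanyl)cyclopropyl](triphenyl)phosphonium tetrafluoroborate, via cyclopropylidene ylide 2 (not isolated), via phosphonium benzenesulfinate 3 (not isolated)
Conditions: n-BuLi, THF, −78 to 0 °C; PhSO2SPh, −78 °C to rt; then aq. NaBF4, CH2Cl2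
Reagents that add atoms: S-phenyl benzenethiosulfonate O=S(=O)(Sc1ccccc1)c1ccccc1; sodium tetrafluoroborate [Na+].F[B-](F)(F)F
Why: Deprotonation gives ylide 2, which is sulfenylated at carbon by the thiosulfonate (ylide sulfenylation), and salt metathesis installs the non-nucleophilic counter-ion; no stereocenter is formed.

Step 2
Reactants: 4 [1-(phenylsulfanyl)cyclopropyl](triphenyl)phosphonium tetrafluoroborate; 5 ethyl 2-methyl-3-oxobutanoate
Product: 8 ethyl 1,2-dimethyl-3-(phenylsulfanyl)cyclopent-2-ene-1-carboxylate (racemic), via sodium enolate 6 (not isolated), via ring-opened phosphorus ylide 7 (not isolated)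
Conditions: NaH, THF, 0 °C; then 4, THF, 65 °C
Reagents that add atoms: none
Why: The soft carbon of enolate 6 opens the cyclopropane of 4 by SN2 attack at a ring CH2 (homo-conjugate addition), which forms the C1–C5 bond of 8 (C1'–C5' of the target) with its quaternary carbon and unveils the sulfur-stabilised ylide 7. Ylide 7 then undergoes an intramolecular Wittig olefination with the acetyl carbonyl, which forms C2=C3 (C2'–C3') and closes the five-membered ring by 5-exo-trig attack of the ylide carbon on C=O followed by oxaphosphetane collapse. The closest known reaction type is the cyclopentannulation of β-dicarbonyl enolates with activated cyclopropylphosphonium salts. The only new stereocenter, C1, arises from an achiral enolate and an achiral electrophile, so 8 forms as a racemate, and the enantiomers are parted in step 5. The step needs C- over O-alkylation, which the soft electrophile and the sodium β-keto ester enolate favour, and olefination of the ketone rather than the ester, which follows from the higher electrophilicity of the ketone and the five-membered transition state. The phenylsulfanyl group both activates the ring opening and marks C3 as a latent ketone, while the acetyl methyl becomes one of the geminal methyl groups.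

Step 3
Reactants: 8 ethyl 1,2-dimethyl-3-(phenylsulfanyl)cyclopent-2-ene-1-carboxylate (racemic)
Product: 9 ethyl 1,2-dimethyl-3-oxocyclopentane-1-carboxylate (racemic; C2 epimers)
Conditions: TiCl4, AcOH–H2O, 25 °C
Reagents that add atoms: water O
Why: Lewis-acid-assisted hydrolysis of the enol thioether (vinyl sulfide hydrolysis) releases the C3 ketone; the C2 stereocenter created here is erased in step 4, so its configuration is immaterial.

Step 4
Reactants: 9 ethyl 1,2-dimethyl-3-oxocyclopentane-1-carboxylate (racemic; C2 epimers)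
Product: 10 ethyl 1,2,2-trimethyl-3-oxocyclopentane-1-carboxylate (racemic)
Conditions: t-BuOK, t-BuOH–THF, 25 °C; then MeI, 0 °C
Reagents that add atoms: iodomethane CI
Why: Under equilibrating conditions the more substituted C2–C3 enolate should predominate and be C-methylated (thermodynamic enolate alkylation), which installs the geminal dimethyl group and removes the C2 stereocenter.

Step 5
Reactants: 10 ethyl 1,2,2-trimethyl-3-oxocyclopentane-1-carboxylate (racemic)
Product: 11 ethyl (1S,3S)-3-hydroxy-1,2,2-trimethylcyclopentane-1-carboxylate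
Conditions: (R)-2-methyl-CBS-oxazaborolidine (20 mol %), BH3·SMe2, THF, −30 °C; MeOH, then aq. work-up; chromatography
Reagents that add atoms: none
Why: Corey–Bakshi–Shibata reduction: the (R)-catalyst should deliver hydride to the same enantioface of the ketone (quaternary C2 large, C4H2 small) in both enantiomers of 10, so C3 becomes (S) throughout; the (1S) enantiomer gives 11 (OH trans to the ester) and the (1R) enantiomer gives the separable cis diastereomer, which parts the enantiomers formed in step 2.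

Step 6
Reactants: 11 ethyl (1S,3S)-3-hydroxy-1,2,2-trimethylcyclopentane-1-carboxylate
Product: 13 1-[(1S,3S)-3-hydroxy-1,2,2-trimethylcyclopentyl]ethan-1-one, via silyl enolate dilithium salt 12 (not isolated)
Conditions: Me3SiCH2Li (3.5 equiv), pentane–THF, 0 °C to rt; then MeOH; aq. NH4Cl
Reagents that add atoms: (trimethylsilyl)methyllithium [Li]C[Si](C)(C)C
Why: After deprotonating the alcohol the reagent adds once to the hindered ester, because the α-silyl ketone is held as its enolate 12, and methanolysis cleaves the C–Si bond (ester to methyl ketone conversion by way of an α-silyl ketone); both stereocenters are spectators.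

Step 7
Reactants: 13 1-[(1S,3S)-3-hydroxy-1,2,2-trimethylcyclopentyl]ethan-1-one
Product: 14 N'-{1-[(1S,3S)-3-hydroxy-1,2,2-trimethylcyclopentyl]ethylidene}-2,4,6-tri(propan-2-yl)benzenesulfonohydrazide
Conditions: 2,4,6-(i-Pr)3C6H2SO2NHNH2, HCl (cat.), MeOH–THF, 25 °C
Reagents that add atoms: 2,4,6-tri(propan-2-yl)benzenesulfonohydrazide NNS(=O)(=O)c1c(C(C)C)cc(C(C)C)cc1C(C)C
Why: Acid-catalysed condensation gives the arenesulfonylhydrazone needed for the Shapiro reaction; the bulky aryl group prevents later ortho-lithiation.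

Step 8
Reactants: 15 2-methylcyclohexane-1,3-dione; 16 methyl bromoacetate
Product: 17 methyl 2-(1-methyl-2,6-dioxocyclohexyl)acetate
Conditions: NaH, DMF, 0 °C to rt
Reagents that add atoms: none
Why: C-Alkylation of the stabilised 1,3-dione enolate by the α-bromo ester (enolate alkylation) creates the quaternary carbon that becomes C8a; the product is achiral.

Step 9
Reactants: 17 methyl 2-(1-methyl-2,6-dioxocyclohexyl)acetate
Product: 19 (3aR,7aR)-3a-methylhexahydro-1-benzofuran-2,4-dione (cis-fused), via hydroxy ester 18 (not isolated)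
Conditions: (S)-2-methyl-CBS-oxazaborolidine (10 mol %), BH3·SMe2 (0.6 equiv), THF, −40 °C; MeOH; then p-TsOH (cat.), toluene, 60 °C
Reagents that add atoms: none
Why: Desymmetrising Corey–Bakshi–Shibata mono-reduction: the (S)-catalyst sets the (R)-carbinol and hydride should enter from the face of the smaller methyl group, so the hydroxyl ends cis to the acetate arm and acid closes the cis-fused γ-lactone, fixing C3a and C7a (later C8a and C8).

Step 10
Reactants: 19 (3aR,7aR)-3a-methylhexahydro-1-benzofuran-2,4-dione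
Product: 21 (3aR,7aR)-3a,5-dimethylhexahydro-1-benzofuran-2,4-dione (C5 epimers), via lithium enolate 20 (not isolated)
Conditions: LiN(i-Pr)2, THF, −78 °C; then MeI, −78 to 0 °C
Reagents that add atoms: iodomethane CI
Why: Kinetic deprotonation occurs at the ketone α-CH2, which is more acidic than the lactone α-CH2, and the enolate is methylated (enolate alkylation); the C5 configuration is irrelevant because C5 becomes sp2 in step 11.

Step 11
Reactants: 21 (3aR,7aR)-3a,5-dimethylhexahydro-1-benzofuran-2,4-dione (C5 epimers)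
Product: 22 (3aR,7aR)-3a,5-dimethyl-2-oxo-2,3,3a,6,7,7a-hexahydro-1-benzofuran-4-yl trifluoromethanesulfonate
Conditions: Tf2O, 2,6-di-tert-butyl-4-methylpyridine, CH2Cl2, 0 °C to rt
Reagents that add atoms: trifluoromethanesulfonic anhydride O=S(=O)(OS(=O)(=O)C(F)(F)F)C(F)(F)F
Why: O-Sulfonylation of the ketone with a hindered pyridine base gives the only possible, tetrasubstituted enol triflate (enol triflate formation), since the other α-carbon is quaternary and the lactone is not enolised.

Step 12
Reactants: 14 N'-{1-[(1S,3S)-3-hydroxy-1,2,2-trimethylcyclopentyl]ethylidene}-2,4,6-tri(propan-2-yl)benzenesulfonohydrazide; 22 (3aR,7aR)-3a,5-dimethyl-2-oxo-2,3,3a,6,7,7a-hexahydro-1-benzofuran-4-yl trifluoromethanesulfonate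
Product: 24 (5R,6R)-5-hydroxy-6-{3-[(1S,3S)-3-hydroxy-1,2,2-trimethylcyclopentyl]-2-oxobut-3-en-1-yl}-2,6-dimethylcyclohex-1-en-1-yl trifluoromethanesulfonate, via vinyllithium 23 (not isolated)
Conditions: 14, n-BuLi (3.1 equiv), THF, −78 to 0 °C; then 22, −78 °C; aq. NH4Cl
Reagents that add atoms: none
Why: Shapiro reaction of 14 (trianion, loss of sulfinate and N2) gives vinyllithium 23, which should add once to the lactone carbonyl of 22 (acyl substitution through a lactolate that is stable at −78 °C) to give the enone and free the C5 hydroxyl; the vinyl triflate should be inert at this temperature and no stereocenter is formed.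

Step 13
Reactants: 24 (5R,6R)-5-hydroxy-6-{3-[(1S,3S)-3-hydroxy-1,2,2-trimethylcyclopentyl]-2-oxobut-3-en-1-yl}-2,6-dimethylcyclohex-1-en-1-yl trifluoromethanesulfonate
Product: 25 (8R,8aS)-8-hydroxy-3-[(1S,3S)-3-hydroxy-1,2,2-trimethylcyclopentyl]-5,8a-dimethyl-6,7,8,8a-tetrahydronaphthalen-2(1H)-one
Conditions: Pd(OAc)2 (10 mol %), PPh3, Et3N, MeCN, 80 °C
Reagents that add atoms: none
Why: Intramolecular Heck reaction: zerovalent palladium inserts into the vinyl triflate and the vinylpalladium should add to the β-CH2 of the enone in the 6-endo-trig mode (5-exo would need bond formation at the α-carbon that carries the tertiary cyclopentyl group), and β-hydride elimination gives the linear dienone and ring A.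

Step 14
Reactants: 25 (8R,8aS)-8-hydroxy-3-[(1S,3S)-3-hydroxy-1,2,2-trimethylcyclopentyl]-5,8a-dimethyl-6,7,8,8a-tetrahydronaphthalen-2(1H)-one
Product: 26 (8S,8aS)-8-bromo-3-[(1R,3R)-3-bromo-1,2,2-trimethylcyclopentyl]-5,8a-dimethyl-6,7,8,8a-tetrahydronaphthalen-2(1H)-one
Conditions: CBr4, PPh3, toluene, 70 °C
Reagents that add atoms: carbon tetrabromide BrC(Br)(Br)Br
Why: Appel reaction: both neopentylic secondary alcohols should be displaced by bromide with SN2 inversion through their oxyphosphonium salts, which sets C8 (S) and C3' (R); no tertiary alcohol is present at this stage.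

Step 15
Reactants: 26 (8S,8aS)-8-bromo-3-[(1R,3R)-3-bromo-1,2,2-trimethylcyclopentyl]-5,8a-dimethyl-6,7,8,8a-tetrahydronaphthalen-2(1H)-one
Product: 27 (4aR,5S,8S,8aS)-8-bromo-3-[(1R,3R)-3-bromo-1,2,2-trimethylcyclopentyl]-4a,5-epoxy-5,8a-dimethyl-4a,5,6,7,8,8a-hexahydronaphthalen-2(1H)-one
Conditions: mCPBA, NaHCO3, CH2Cl2, 0 °C
Reagents that add atoms: 3-chloroperoxybenzoic acid OOC(=O)c1cccc(Cl)c1
Why: Prilezhaev epoxidation should take place at the more electron-rich tetrasubstituted γ,δ-alkene from the face opposite the axial C8a methyl group, which sets the C4a–O bond anti to that methyl.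

Step 16
Reactants: 27 (4aR,5S,8S,8aS)-8-bromo-3-[(1R,3R)-3-bromo-1,2,2-trimethylcyclopentyl]-4a,5-epoxy-5,8a-dimethyl-4a,5,6,7,8,8a-hexahydronaphthalen-2(1H)-one
Product: 28 (4aR,5R,8S,8aS)-8-bromo-3-[(1R,3R)-3-bromo-1,2,2-trimethylcyclopentyl]-4a,5-dihydroxy-5,8a-dimethyl-4a,5,6,7,8,8a-hexahydronaphthalen-2(1H)-one
Conditions: HClO4 (cat.), THF–H2O, 0 °C to rt
Reagents that add atoms: water O
Why: Acid-catalysed epoxide hydrolysis: water should attack the tertiary, non-allylic C5 with inversion (trans-diaxial opening, Fürst–Plattner rule), which retains the C4a–O bond and gives the trans-4a,5-diol with C5 (R).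

**Compound list**

1 | cyclopropyl(triphenyl)phosphonium bromide | [Br-].C1CC1[P+](c1ccccc1)(c1ccccc1)c1ccccc1 | starting material
2 | cyclopropylidene(triphenyl)-λ5-phosphane | C1CC1=P(c1ccccc1)(c1ccccc1)c1ccccc1 | intermediate
3 | [1-(phenylsulfanyl)cyclopropyl](triphenyl)phosphonium benzenesulfinate | [O-]S(=O)c1ccccc1.c1ccc(cc1)SC1(CC1)[P+](c1ccccc1)(c1ccccc1)c1ccccc1 | intermediate
4 | [1-(phenylsulfanyl)cyclopropyl](triphenyl)phosphonium tetrafluoroborate | F[B-](F)(F)F.c1ccc(cc1)SC1(CC1)[P+](c1ccccc1)(c1ccccc1)c1ccccc1 | intermediate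
5 | ethyl 2-methyl-3-oxobutanoate | CCOC(=O)C(C)C(C)=O | starting material
6 | sodium enolate of 5 (sodium 4-ethoxy-3-methyl-4-oxobut-2-en-2-olate) | CCOC(=O)C(C)=C(C)[O-].[Na+] | intermediate
7 | ethyl 2-acetyl-2-methyl-5-(phenylsulfanyl)-5-(triphenyl-λ5-phosphanylidene)pentanoate | CCOC(=O)C(C)(CCC(Sc1ccccc1)=P(c1ccccc1)(c1ccccc1)c1ccccc1)C(C)=O | intermediate
8 | ethyl 1,2-dimethyl-3-(phenylsulfanyl)cyclopent-2-ene-1-carboxylate (racemic) | CCOC(=O)C1(C)CCC(Sc2ccccc2)=C1C | intermediate
9 | ethyl 1,2-dimethyl-3-oxocyclopentane-1-carboxylate (racemic; C2 epimers) | CCOC(=O)C1(C)CCC(=O)C1C | intermediate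
10 | ethyl 1,2,2-trimethyl-3-oxocyclopentane-1-carboxylate (racemic) | CCOC(=O)C1(C)CCC(=O)C1(C)C | intermediate
11 | ethyl (1S,3S)-3-hydroxy-1,2,2-trimethylcyclopentane-1-carboxylate (OH trans to the ester) | CC1(C)[C@@H](O)CC[C@]1(C)C(=O)OCC | intermediate
12 | lithium 1-[(1S,3S)-3-(lithiooxy)-1,2,2-trimethylcyclopentyl]-2-(trimethylsilyl)ethen-1-olate | CC1(C)[C@@H](O[Li])CC[C@]1(C)C(O[Li])=C[Si](C)(C)C | intermediate
13 | 1-[(1S,3S)-3-hydroxy-1,2,2-trimethylcyclopentyl]ethan-1-one | CC1(C)[C@@H](O)CC[C@]1(C)C(C)=O | intermediate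
14 | N'-{1-[(1S,3S)-3-hydroxy-1,2,2-trimethylcyclopentyl]ethylidene}-2,4,6-tri(propan-2-yl)benzenesulfonohydrazide | CC1(C)[C@@H](O)CC[C@]1(C)C(C)=NNS(=O)(=O)c1c(C(C)C)cc(C(C)C)cc1C(C)C | intermediate
15 | 2-methylcyclohexane-1,3-dione | CC1C(=O)CCCC1=O | starting material
16 | methyl bromoacetate | COC(=O)CBr | starting material
17 | methyl 2-(1-methyl-2,6-dioxocyclohexyl)acetate | COC(=O)CC1(C)C(=O)CCCC1=O | intermediate
18 | methyl 2-[(1R,2R)-2-hydroxy-1-methyl-6-oxocyclohexyl]acetate | COC(=O)C[C@]1(C)[C@H](O)CCCC1=O | intermediate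
19 | (3aR,7aR)-3a-methylhexahydro-1-benzofuran-2,4-dione (cis-fused) | O=C1CCC[C@H]2OC(=O)C[C@@]12C | intermediate
20 | lithium (3aR,7aR)-3a-methyl-2-oxo-2,3,3a,6,7,7a-hexahydro-1-benzofuran-4-olate | [Li]OC1=CCC[C@H]2OC(=O)C[C@@]12C | intermediate
21 | (3aR,7aR)-3a,5-dimethylhexahydro-1-benzofuran-2,4-dione (C5 epimers) | O=C1C(C)CC[C@H]2OC(=O)C[C@@]12C | intermediate
22 | (3aR,7aR)-3a,5-dimethyl-2-oxo-2,3,3a,6,7,7a-hexahydro-1-benzofuran-4-yl trifluoromethanesulfonate | FC(F)(F)S(=O)(=O)OC1=C(C)CC[C@H]2OC(=O)C[C@@]12C | intermediate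
23 | 1-[3-(lithiooxy)-1,2,2-trimethylcyclopentyl]ethenyllithium (ring configuration as in 13) | CC1(C)[C@@H](O[Li])CC[C@]1(C)C([Li])=C | intermediate
24 | (5R,6R)-5-hydroxy-6-{3-[(1S,3S)-3-hydroxy-1,2,2-trimethylcyclopentyl]-2-oxobut-3-en-1-yl}-2,6-dimethylcyclohex-1-en-1-yl trifluoromethanesulfonate | CC1(C)[C@@H](O)CC[C@]1(C)C(=C)C(=O)C[C@]2(C)[C@H](O)CCC(C)=C2OS(=O)(=O)C(F)(F)F | intermediate
25 | (8R,8aS)-8-hydroxy-3-[(1S,3S)-3-hydroxy-1,2,2-trimethylcyclopentyl]-5,8a-dimethyl-6,7,8,8a-tetrahydronaphthalen-2(1H)-one | CC1(C)[C@@H](O)CC[C@]1(C)C1=CC2=C(C)CC[C@@H](O)[C@@]2(C)CC1=O | intermediate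
26 | (8S,8aS)-8-bromo-3-[(1R,3R)-3-bromo-1,2,2-trimethylcyclopentyl]-5,8a-dimethyl-6,7,8,8a-tetrahydronaphthalen-2(1H)-one | CC1(C)[C@H](Br)CC[C@]1(C)C1=CC2=C(C)CC[C@H](Br)[C@@]2(C)CC1=O | intermediate
27 | (4aR,5S,8S,8aS)-8-bromo-3-[(1R,3R)-3-bromo-1,2,2-trimethylcyclopentyl]-4a,5-epoxy-5,8a-dimethyl-4a,5,6,7,8,8a-hexahydronaphthalen-2(1H)-one | CC1(C)[C@H](Br)CC[C@]1(C)C1=C[C@@]23O[C@@]3(C)CC[C@H](Br)[C@@]2(C)CC1=O | intermediate
28 | (4aR,5R,8S,8aS)-8-bromo-3-[(1R,3R)-3-bromo-1,2,2-trimethylcyclopentyl]-4a,5-dihydroxy-5,8a-dimethyl-4a,5,6,7,8,8a-hexahydronaphthalen-2(1H)-one | CC1(C)[C@H](Br)CC[C@]1(C)C1=C[C@]2(O)[C@](C)(O)CC[C@H](Br)[C@@]2(C)CC1=O | target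

**Total step count:** 16. **Longest linear sequence:** 12 steps (steps 1–7, then 12–16).

**Steps most likely to fail**

1. Step 14. Displacement at the two neopentylic carbinols may be overtaken by E2 elimination or by a Wagner–Meerwein methyl shift, or inversion at C8 may stay incomplete. Fallback: from 25, both alcohols are converted with Tf2O and pyridine (CH2Cl2, −20 °C) into (8R,8aS)-5,8a-dimethyl-2-oxo-3-[(1S,3S)-1,2,2-trimethyl-3-(trifluoromethanesulfonyloxy)cyclopentyl]-1,2,6,7,8,8a-hexahydronaphthalen-8-yl trifluoromethanesulfonate F1. Displacement of this isolated bis-sulfonate with Bu4NBr in toluene at low temperature should give both bromides with inversion, and the route is rejoined at 26.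

2. Step 13. The vinylpalladium intermediate may cyclise in the 5-exo mode or be reduced before it closes the six-membered ring. Fallback: from 24, Stille coupling with tributyl(vinyl)stannane (Pd(PPh3)4, LiCl, THF, 60 °C) should give (1R,2S)-3-ethenyl-2-{3-[(1S,3S)-3-hydroxy-1,2,2-trimethylcyclopentyl]-2-oxobut-3-en-1-yl}-2,4-dimethylcyclohex-3-en-1-ol F2. Ring-closing metathesis with the second-generation Hoveyda–Grubbs catalyst (toluene, 80 °C) then joins the enone methylene and the new vinyl group with loss of ethene, and the route is rejoined at 25.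

3. Step 4. Enolate equilibration may fail to favour the hindered C2 position, which would lead to methylation at C4 and to over-alkylation. Fallback: from 9, TMSCl, NaI and Et3N in MeCN should give the more substituted silyl enol ether, ethyl 1,2-dimethyl-3-[(trimethylsilyl)oxy]cyclopent-2-ene-1-carboxylate F3. Simmons–Smith cyclopropanation (Et2Zn, CH2I2, CH2Cl2) converts it into ethyl 1,2-dimethyl-5-[(trimethylsilyl)oxy]bicyclo[3.1.0]hexane-2-carboxylate F4. Acid methanolysis (p-TsOH, MeOH) opens the siloxycyclopropane at its CH2 carbon to the geminal dimethyl ketone, and the route is rejoined at 10.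

**Further compounds**

F1 | step 14 | (8R,8aS)-5,8a-dimethyl-2-oxo-3-[(1S,3S)-1,2,2-trimethyl-3-(trifluoromethanesulfonyloxy)cyclopentyl]-1,2,6,7,8,8a-hexahydronaphthalen-8-yl trifluoromethanesulfonate | CC1(C)[C@@H](OS(=O)(=O)C(F)(F)F)CC[C@]1(C)C1=CC2=C(C)CC[C@@H](OS(=O)(=O)C(F)(F)F)[C@@]2(C)CC1=O
F2 | step 13 | (1R,2S)-3-ethenyl-2-{3-[(1S,3S)-3-hydroxy-1,2,2-trimethylcyclopentyl]-2-oxobut-3-en-1-yl}-2,4-dimethylcyclohex-3-en-1-ol | CC1(C)[C@@H](O)CC[C@]1(C)C(=C)C(=O)C[C@]2(C)[C@H](O)CCC(C)=C2C=C
F3 | step 4 | ethyl 1,2-dimethyl-3-[(trimethylsilyl)oxy]cyclopent-2-ene-1-carboxylate (racemic) | CCOC(=O)C1(C)CCC(O[Si](C)(C)C)=C1C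
F4 | step 4 | ethyl 1,2-dimethyl-5-[(trimethylsilyl)oxy]bicyclo[3.1.0]hexane-2-carboxylate (racemic; diastereomers) | CCOC(=O)C1(C)CCC2(O[Si](C)(C)C)CC12C
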